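**Retrosynthetic overview**
- Target ⇐ removal of six MOM ethers ⇐ Claisen–Schmidt condensation of a ring-A methyl ketone with 4-hydroxybenzaldehyde; the methyl ketone comes from an aryl bromide by Heck arylation of a vinyl ether. (Ring A is the 2,6-dioxygenated aryl, ring B the aroyl ring, ring C the 2,4-dioxygenated aryl.)
- Cyclohexene–ring A bond ⇐ 1,4-addition of an arylcopper (from a directed magnesiation) to a 1-aroylcyclohexa-1,3-diene, anti to the ring-C aryl, then protonation; the dienone ⇐ vinyl triflate reduction of a β-diketone ⇐ C-acylation of (S)-5-aryl-3-methylcyclohex-2-enone with a ring-B Weinreb amide.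
- Key step: enantioselective rhodium-catalysed two-carbon ring expansion of a prochiral allenyl cyclobutanol to that cyclohexenone. It forms the only ring that is built (the cyclobutane is bought as 3-oxocyclobutanecarboxylic acid) and sets the aryl-bearing stereocentre.
- All three resorcinol rings come from one hub, 1-bromo-2,4-bis(methoxymethoxy)benzene.

The sense of induction in step 6 is not assigned in advance; the ligand antipode that leads to 10 is used (MOM = methoxymethyl).

**Step 1**
Reactants: 1 resorcinol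
Product: 2 1,3-bis(methoxymethoxy)benzene
Conditions: NaH, MOMCl, DMF, 0 °C → rt
Reagents that add atoms: chloromethyl methyl ether, COCCl
Why: Williamson-type acetal protection of both phenols; the MOM ethers later direct the ortho-metalations.

**Step 2**
Reactants: 2 1,3-bis(methoxymethoxy)benzene
Product: 3 1-bromo-2,4-bis(methoxymethoxy)benzene
Conditions: NBS, MeCN, 0 °C
Reagents that add atoms: N-bromosuccinimide, O=C1CCC(=O)N1Br
Why: electrophilic aromatic bromination goes para to one and ortho to the other alkoxy group, leaving the hindered position between the two oxygens free.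

**Step 3**
Reactants: 3 1-bromo-2,4-bis(methoxymethoxy)benzene; 4 3-oxocyclobutane-1-carboxylic acid
Product: 5 3-[2,4-bis(methoxymethoxy)phenyl]cyclobutan-1-one
Conditions: Ir[dF(CF3)ppy]2(dtbbpy)PF6 (1 mol%), NiCl2·glyme (10 mol%), dtbbpy, Cs2CO3, DMF, blue LEDs, rt
Reagents that add atoms: none
Why: metallaphotoredox decarboxylative C(sp3)–C(sp2) cross-coupling, in which the carboxylate is oxidised to the 3-oxocyclobutyl radical and nickel couples it with the aryl bromide; the product is achiral.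

**Step 4**
Reactants: 5 3-[2,4-bis(methoxymethoxy)phenyl]cyclobutan-1-one; 6 ethynylmagnesium bromide
Product: 7 cis-3-[2,4-bis(methoxymethoxy)phenyl]-1-ethynylcyclobutan-1-ol
Conditions: THF, −78 → 0 °C; then H2O
Reagents that add atoms: none
Why: Grignard 1,2-addition in which the nucleophile enters trans to the 3-aryl group, giving the cis alcohol (hydroxyl and aryl on the same face; minor isomer removed by chromatography) whose two ring CH2–C(OH) bonds are enantiotopic.

**Step 5**
Reactants: 7 cis-3-[2,4-bis(methoxymethoxy)phenyl]-1-ethynylcyclobutan-1-ol; 8 formaldehyde (as paraformaldehyde)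
Product: 9 cis-3-[2,4-bis(methoxymethoxy)phenyl]-1-(propa-1,2-dien-1-yl)cyclobutan-1-ol
Conditions: (CH2O)n, CuI (0.5 equiv), Cy2NH, dioxane, reflux
Reagents that add atoms: none
Why: Crabbé homologation (Mannich base, then copper-mediated 1,5-hydride transfer) turns the terminal alkyne into the terminal allene without touching the tertiary alcohol.

**Step 6**
Reactants: 9 cis-3-[2,4-bis(methoxymethoxy)phenyl]-1-(propa-1,2-dien-1-yl)cyclobutan-1-ol
Product: 10 (S)-5-[2,4-bis(methoxymethoxy)phenyl]-3-methylcyclohex-2-en-1-one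
Conditions: [Rh(cod)OH]2 (2.5 mol%), DTBM-SEGPHOS (6 mol%, enantiomer matched to the required C5 configuration of 10), toluene, 80 °C
Reagents that add atoms: none
Why: Proposed new method: the monovalent rhodium alkoxide of 9 undergoes ligand-controlled β-carbon elimination of one of the two enantiotopic ring C–C bonds, the primary alkyl–rhodium adds to the central allene carbon (six-membered ring closure) faster than it β-hydride eliminates, and protonation of the rhodium dienolate at the terminal CH2 gives the 3-methyl enone, so this stepwise, non-pericyclic ring expansion builds the cyclohexene and sets the (S) centre; the closest known reaction is the same rhodium-catalysed ring expansion of 3,3-disubstituted allenyl cyclobutanols to cyclohexenones with quaternary centres, not shown for a 3-monoaryl substrate whose alkyl–rhodium carries a β-hydrogen.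

**Step 7**
Reactants: 3 1-bromo-2,4-bis(methoxymethoxy)benzene; 11 3-methylbutanal
Product: 15 1-bromo-2,4-bis(methoxymethoxy)-3-[(E)-3-methylbut-1-en-1-yl]benzene, via aryllithium 12 (not isolated), via lithium alkoxide 13 (not isolated), via mesylate 14 (not isolated)
Conditions: LiTMP (lithium 2,2,6,6-tetramethylpiperidide), THF, −78 °C; 11, −78 → 0 °C; MsCl, 0 °C; DBU, 50 °C
Reagents that add atoms: none
Why: directed ortho-lithiation between the two MOM ethers, addition to the aldehyde, then mesylation and base-induced elimination of the benzylic mesylate give the conjugated styrene with the thermodynamic (E) geometry.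

**Step 8**
Reactants: 15 1-bromo-2,4-bis(methoxymethoxy)-3-[(E)-3-methylbut-1-en-1-yl]benzene; 16 N-methoxy-N-methylcarbamoyl chloride
Product: 18 N-methoxy-N-methyl-2,4-bis(methoxymethoxy)-3-[(E)-3-methylbut-1-en-1-yl]benzamide, via aryllithium 17 (not isolated)
Conditions: n-BuLi, THF, −78 °C; then 16, −78 → 0 °C
Reagents that add atoms: none
Why: bromine–lithium exchange fixes the acylation site and the carbamoyl chloride traps the aryllithium as a Weinreb amide without over-addition.

**Step 9**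
Reactants: 10 (S)-5-[2,4-bis(methoxymethoxy)phenyl]-3-methylcyclohex-2-en-1-one; 18 N-methoxy-N-methyl-2,4-bis(methoxymethoxy)-3-[(E)-3-methylbut-1-en-1-yl]benzamide
Product: 20 (5S,6R)-6-{2,4-bis(methoxymethoxy)-3-[(E)-3-methylbut-1-en-1-yl]benzoyl}-5-[2,4-bis(methoxymethoxy)phenyl]-3-methylcyclohex-2-en-1-one, via lithium dienolate 19 (not isolated)
Conditions: LDA (lithium diisopropylamide), THF, −78 °C; 18, −78 → −20 °C; then H2O
Reagents that add atoms: none
Why: kinetic deprotonation of the enone at the α′ CH2 and Claisen-type C-acylation by the Weinreb amide (the chelated tetrahedral adduct stops further reaction); the aroyl group sits trans to the neighbouring aryl, and this enolisable centre is erased in step 10.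

**Step 10**
Reactants: 20 (5S,6R)-6-{2,4-bis(methoxymethoxy)-3-[(E)-3-methylbut-1-en-1-yl]benzoyl}-5-[2,4-bis(methoxymethoxy)phenyl]-3-methylcyclohex-2-en-1-one
Product: 21 (3R)-2-{2,4-bis(methoxymethoxy)-3-[(E)-3-methylbut-1-en-1-yl]benzoyl}-3-[2,4-bis(methoxymethoxy)phenyl]-5-methylcyclohexa-1,5-dien-1-yl trifluoromethanesulfonate
Conditions: PhNTf2, i-Pr2NEt, DMAP (cat.), CH2Cl2, rt
Reagents that add atoms: N-phenyl-bis(trifluoromethanesulfonimide), O=S(=O)(N(c1ccccc1)S(=O)(=O)C(F)(F)F)C(F)(F)F
Why: O-sulfonylation of the β-diketone on the ring oxygen, which gives the endocyclic, linearly conjugated enol triflate with less allylic 1,3-strain than the exocyclic one (the descriptor changes from S to R only because the priorities change).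

**Step 11**
Reactants: 21 (3R)-2-{2,4-bis(methoxymethoxy)-3-[(E)-3-methylbut-1-en-1-yl]benzoyl}-3-[2,4-bis(methoxymethoxy)phenyl]-5-methylcyclohexa-1,5-dien-1-yl trifluoromethanesulfonate
Product: 22 {(6R)-6-[2,4-bis(methoxymethoxy)phenyl]-4-methylcyclohexa-1,3-dien-1-yl}{2,4-bis(methoxymethoxy)-3-[(E)-3-methylbut-1-en-1-yl]phenyl}methanone
Conditions: Pd(OAc)2 (5 mol%), PPh3, HCO2H, Bu3N, DMF, 60 °C
Reagents that add atoms: none
Why: palladium-catalysed formate reduction of the vinyl triflate (oxidative addition, decarboxylation of formate, reductive elimination) removes the ring oxygen and leaves the 1-aroyl-1,3-diene; the dienone is used at once under argon.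

**Step 12**
Reactants: 3 1-bromo-2,4-bis(methoxymethoxy)benzene; 22 {(6R)-6-[2,4-bis(methoxymethoxy)phenyl]-4-methylcyclohexa-1,3-dien-1-yl}{2,4-bis(methoxymethoxy)-3-[(E)-3-methylbut-1-en-1-yl]phenyl}methanone
Product: 25 [(1R,2S,6S)-2-[3-bromo-2,6-bis(methoxymethoxy)phenyl]-6-[2,4-bis(methoxymethoxy)phenyl]-4-methylcyclohex-3-en-1-yl]{2,4-bis(methoxymethoxy)-3-[(E)-3-methylbut-1-en-1-yl]phenyl}methanone, via arylmagnesium chloride 23 (not isolated), via arylcopper 24 (not isolated)
Conditions: 3, TMPMgCl·LiCl (2,2,6,6-tetramethylpiperidylmagnesium chloride–lithium chloride, 1.2 equiv), THF, 0 °C → rt; CuBr·SMe2, −40 °C; BF3·OEt2, −78 °C; 22, −78 → −40 °C; AcOH, −78 °C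
Reagents that add atoms: none
Why: directed ortho-magnesiation with the Knochel–Hauser base at the C–H flanked by both chelating MOM ethers gives an aryl Grignard reagent that leaves the C–Br bond alone and transmetalates cleanly to copper, and the Lewis-acid-assisted organocopper conjugate addition (1,4 rather than 1,6) then delivers the aryl to the β-carbon anti to the pseudoaxial ring-C aryl, setting the 2,6-trans relationship, after which the exocyclic enolate is protonated from the face opposite the bulkier new 2,6-disubstituted aryl, setting C1 with the aroyl cis to ring A and trans to ring C.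

**Step 13**
Reactants: 25 [(1R,2S,6S)-2-[3-bromo-2,6-bis(methoxymethoxy)phenyl]-6-[2,4-bis(methoxymethoxy)phenyl]-4-methylcyclohex-3-en-1-yl]{2,4-bis(methoxymethoxy)-3-[(E)-3-methylbut-1-en-1-yl]phenyl}methanone; 26 butyl vinyl ether
Product: 28 [(1R,2S,6S)-2-[3-acetyl-2,6-bis(methoxymethoxy)phenyl]-6-[2,4-bis(methoxymethoxy)phenyl]-4-methylcyclohex-3-en-1-yl]{2,4-bis(methoxymethoxy)-3-[(E)-3-methylbut-1-en-1-yl]phenyl}methanone, via enol ether 27 (not isolated)
Conditions: Pd(OAc)2 (5 mol%), dppp, Et3N, ethylene glycol, 115 °C; then 1 M HCl, THF, rt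
Reagents that add atoms: water, O
Why: Heck reaction with regioselective α-arylation of the electron-rich vinyl ether (cationic pathway with a bidentate phosphine in a hydrogen-bond-donor solvent), then mild hydrolysis of the enol ether to the methyl ketone.

**Step 14**
Reactants: 29 p-cresol
Product: 30 4-hydroxybenzaldehyde
Conditions: O2 (1 atm), CoCl2 (1 mol%), NaOH, MeOH, 60 °C; then aq. HCl
Reagents that add atoms: dioxygen, O=O
Why: cobalt-catalysed aerobic benzylic oxidation of the para-cresolate through its quinone methide, which stops at the aldehyde.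

**Step 15**
Reactants: 28 [(1R,2S,6S)-2-[3-acetyl-2,6-bis(methoxymethoxy)phenyl]-6-[2,4-bis(methoxymethoxy)phenyl]-4-methylcyclohex-3-en-1-yl]{2,4-bis(methoxymethoxy)-3-[(E)-3-methylbut-1-en-1-yl]phenyl}methanone; 30 4-hydroxybenzaldehyde
Product: 31 [(1R,2S,6S)-2-{3-[(E)-3-(4-hydroxyphenyl)prop-2-enoyl]-2,6-bis(methoxymethoxy)phenyl}-6-[2,4-bis(methoxymethoxy)phenyl]-4-methylcyclohex-3-en-1-yl]{2,4-bis(methoxymethoxy)-3-[(E)-3-methylbut-1-en-1-yl]phenyl}methanone
Conditions: KOH, EtOH/H2O, rt; then AcOH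
Reagents that add atoms: none
Why: Claisen–Schmidt crossed aldol condensation of the methyl ketone with the non-enolisable aldehyde gives the (E)-enone, while the other ketone has only a hindered methine α-hydrogen and cannot condense.

**Step 16**
Reactants: 31 [(1R,2S,6S)-2-{3-[(E)-3-(4-hydroxyphenyl)prop-2-enoyl]-2,6-bis(methoxymethoxy)phenyl}-6-[2,4-bis(methoxymethoxy)phenyl]-4-methylcyclohex-3-en-1-yl]{2,4-bis(methoxymethoxy)-3-[(E)-3-methylbut-1-en-1-yl]phenyl}methanone
Product: 32 [(1R,2S,6S)-2-{2,6-dihydroxy-3-[(E)-3-(4-hydroxyphenyl)prop-2-enoyl]phenyl}-6-(2,4-dihydroxyphenyl)-4-methylcyclohex-3-en-1-yl]{2,4-dihydroxy-3-[(E)-3-methylbut-1-en-1-yl]phenyl}methanone (CNP0140882.1)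
Conditions: TMSOTf, 2,2′-bipyridyl, CH2Cl2, 0 °C → rt; then H2O
Reagents that add atoms: none
Why: buffered, non-protic Lewis-acid cleavage of the aryl MOM acetals (aryl silyl ethers, then phenols on adding water) avoids the strong protic acid that would cyclise the ortho-hydroxystyrene or ketalise the cis aroyl/ring-A pair; no stereocentre is touched.

**Compound list**
1 | resorcinol | Oc1cccc(O)c1 | starting material
2 | 1,3-bis(methoxymethoxy)benzene | COCOc1cccc(OCOC)c1 | intermediate
3 | 1-bromo-2,4-bis(methoxymethoxy)benzene | COCOc1ccc(Br)c(OCOC)c1 | intermediate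
4 | 3-oxocyclobutane-1-carboxylic acid | O=C1CC(C(=O)O)C1 | starting material
5 | 3-[2,4-bis(methoxymethoxy)phenyl]cyclobutan-1-one | O=C1CC(c2ccc(OCOC)cc2OCOC)C1 | intermediate
6 | ethynylmagnesium bromide | C#C[Mg]Br | starting material
7 | cis-3-[2,4-bis(methoxymethoxy)phenyl]-1-ethynylcyclobutan-1-ol (OH and aryl on the same face) | O[C@@]1(C#C)C[C@@H](c2ccc(OCOC)cc2OCOC)C1 | intermediate
8 | formaldehyde (used as paraformaldehyde) | C=O | starting material
9 | cis-3-[2,4-bis(methoxymethoxy)phenyl]-1-(propa-1,2-dien-1-yl)cyclobutan-1-ol | O[C@@]1(C=C=C)C[C@@H](c2ccc(OCOC)cc2OCOC)C1 | intermediate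
10 | (S)-5-[2,4-bis(methoxymethoxy)phenyl]-3-methylcyclohex-2-en-1-one | CC1=CC(=O)C[C@@H](c2ccc(OCOC)cc2OCOC)C1 | intermediate
11 | 3-methylbutanal | CC(C)CC=O | starting material
12 | [3-bromo-2,6-bis(methoxymethoxy)phenyl]lithium | [Li]c1c(OCOC)ccc(Br)c1OCOC | intermediate
13 | lithium 1-[3-bromo-2,6-bis(methoxymethoxy)phenyl]-3-methylbutan-1-olate (racemic) | [Li]OC(CC(C)C)c1c(OCOC)ccc(Br)c1OCOC | intermediate
14 | 1-[3-bromo-2,6-bis(methoxymethoxy)phenyl]-3-methylbutyl methanesulfonate (racemic) | CS(=O)(=O)OC(CC(C)C)c1c(OCOC)ccc(Br)c1OCOC | intermediate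
15 | 1-bromo-2,4-bis(methoxymethoxy)-3-[(E)-3-methylbut-1-en-1-yl]benzene | CC(C)/C=C/c1c(OCOC)ccc(Br)c1OCOC | intermediate
16 | N-methoxy-N-methylcarbamoyl chloride | CON(C)C(Cl)=O | starting material
17 | {2,4-bis(methoxymethoxy)-3-[(E)-3-methylbut-1-en-1-yl]phenyl}lithium | [Li]c1ccc(OCOC)c(/C=C/C(C)C)c1OCOC | intermediate
18 | N-methoxy-N-methyl-2,4-bis(methoxymethoxy)-3-[(E)-3-methylbut-1-en-1-yl]benzamide | CON(C)C(=O)c1ccc(OCOC)c(/C=C/C(C)C)c1OCOC | intermediate
19 | lithium (3S)-3-[2,4-bis(methoxymethoxy)phenyl]-5-methylcyclohexa-1,5-dien-1-olate | CC1=CC(O[Li])=C[C@@H](c2ccc(OCOC)cc2OCOC)C1 | intermediate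
20 | (5S,6R)-6-{2,4-bis(methoxymethoxy)-3-[(E)-3-methylbut-1-en-1-yl]benzoyl}-5-[2,4-bis(methoxymethoxy)phenyl]-3-methylcyclohex-2-en-1-one (drawn as diketone, largely enolised) | CC1=CC(=O)[C@H](C(=O)c2ccc(OCOC)c(/C=C/C(C)C)c2OCOC)[C@@H](c2ccc(OCOC)cc2OCOC)C1 | intermediate
21 | (3R)-2-{2,4-bis(methoxymethoxy)-3-[(E)-3-methylbut-1-en-1-yl]benzoyl}-3-[2,4-bis(methoxymethoxy)phenyl]-5-methylcyclohexa-1,5-dien-1-yl trifluoromethanesulfonate | CC1=CC(OS(=O)(=O)C(F)(F)F)=C(C(=O)c2ccc(OCOC)c(/C=C/C(C)C)c2OCOC)[C@@H](c2ccc(OCOC)cc2OCOC)C1 | intermediate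
22 | {(6R)-6-[2,4-bis(methoxymethoxy)phenyl]-4-methylcyclohexa-1,3-dien-1-yl}{2,4-bis(methoxymethoxy)-3-[(E)-3-methylbut-1-en-1-yl]phenyl}methanone | CC1=CC=C(C(=O)c2ccc(OCOC)c(/C=C/C(C)C)c2OCOC)[C@@H](c2ccc(OCOC)cc2OCOC)C1 | intermediate
23 | [3-bromo-2,6-bis(methoxymethoxy)phenyl]magnesium chloride (as its lithium chloride complex) | Cl[Mg]c1c(OCOC)ccc(Br)c1OCOC | intermediate
24 | [3-bromo-2,6-bis(methoxymethoxy)phenyl]copper | [Cu]c1c(OCOC)ccc(Br)c1OCOC | intermediate
25 | [(1R,2S,6S)-2-[3-bromo-2,6-bis(methoxymethoxy)phenyl]-6-[2,4-bis(methoxymethoxy)phenyl]-4-methylcyclohex-3-en-1-yl]{2,4-bis(methoxymethoxy)-3-[(E)-3-methylbut-1-en-1-yl]phenyl}methanone | CC1=C[C@H](c2c(OCOC)ccc(Br)c2OCOC)[C@H](C(=O)c2ccc(OCOC)c(/C=C/C(C)C)c2OCOC)[C@@H](c2ccc(OCOC)cc2OCOC)C1 | intermediate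
26 | butyl vinyl ether | C=COCCCC | starting material
27 | [(1R,2S,6S)-2-[3-(1-butoxyethenyl)-2,6-bis(methoxymethoxy)phenyl]-6-[2,4-bis(methoxymethoxy)phenyl]-4-methylcyclohex-3-en-1-yl]{2,4-bis(methoxymethoxy)-3-[(E)-3-methylbut-1-en-1-yl]phenyl}methanone | CC1=C[C@H](c2c(OCOC)ccc(C(=C)OCCCC)c2OCOC)[C@H](C(=O)c2ccc(OCOC)c(/C=C/C(C)C)c2OCOC)[C@@H](c2ccc(OCOC)cc2OCOC)C1 | intermediate
28 | [(1R,2S,6S)-2-[3-acetyl-2,6-bis(methoxymethoxy)phenyl]-6-[2,4-bis(methoxymethoxy)phenyl]-4-methylcyclohex-3-en-1-yl]{2,4-bis(methoxymethoxy)-3-[(E)-3-methylbut-1-en-1-yl]phenyl}methanone | CC1=C[C@H](c2c(OCOC)ccc(C(C)=O)c2OCOC)[C@H](C(=O)c2ccc(OCOC)c(/C=C/C(C)C)c2OCOC)[C@@H](c2ccc(OCOC)cc2OCOC)C1 | intermediate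
29 | p-cresol (4-methylphenol) | Cc1ccc(O)cc1 | starting material
30 | 4-hydroxybenzaldehyde | O=Cc1ccc(O)cc1 | intermediate
31 | [(1R,2S,6S)-2-{3-[(E)-3-(4-hydroxyphenyl)prop-2-enoyl]-2,6-bis(methoxymethoxy)phenyl}-6-[2,4-bis(methoxymethoxy)phenyl]-4-methylcyclohex-3-en-1-yl]{2,4-bis(methoxymethoxy)-3-[(E)-3-methylbut-1-en-1-yl]phenyl}methanone | CC1=C[C@H](c2c(OCOC)ccc(C(=O)/C=C/c3ccc(O)cc3)c2OCOC)[C@H](C(=O)c2ccc(OCOC)c(/C=C/C(C)C)c2OCOC)[C@@H](c2ccc(OCOC)cc2OCOC)C1 | intermediate
32 | [(1R,2S,6S)-2-{2,6-dihydroxy-3-[(E)-3-(4-hydroxyphenyl)prop-2-enoyl]phenyl}-6-(2,4-dihydroxyphenyl)-4-methylcyclohex-3-en-1-yl]{2,4-dihydroxy-3-[(E)-3-methylbut-1-en-1-yl]phenyl}methanone (CNP0140882.1) | CC1=C[C@H](c2c(O)ccc(C(=O)/C=C/c3ccc(O)cc3)c2O)[C@H](C(=O)c2ccc(O)c(/C=C/C(C)C)c2O)[C@@H](c2ccc(O)cc2O)C1 | target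

**Totals**
Total step count: 16. Longest linear sequence: 13 steps (steps 1–6, 9–13, 15 and 16).

**Three steps most likely to fail**

Step 6 (the proposed new ring expansion): β-hydride elimination of the alkyl–rhodium, or low enantioselection, may win. The fallback uses known chemistry, sets out from 3 and returns at 10. Bromine–lithium exchange on 3 (n-BuLi) and formylation with DMF give 2,4-bis(methoxymethoxy)benzaldehyde F1. Aldol condensation with acetone (aq. NaOH) gives (E)-4-[2,4-bis(methoxymethoxy)phenyl]but-3-en-2-one F2. Mukaiyama–Michael addition of 2-(trimethylsilyloxy)propene (cat. Sc(OTf)3, CH2Cl2, −78 °C, aqueous work-up) gives 4-[2,4-bis(methoxymethoxy)phenyl]heptane-2,6-dione F3. This prochiral diketone is closed by the known primary-amine-catalysed desymmetrising intramolecular aldol condensation (9-amino-9-deoxy-epi-cinchona alkaloid with an acid co-catalyst), which delivers 5-substituted 3-methylcyclohex-2-enones in high ee, here 10.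

Step 12 (magnesiation, then arylcopper addition): 1,6-addition to the dienone, the wrong facial sense, or a sluggish hindered aryl transfer from copper are possible. The fallback sets out from 3 and 22 and returns at 25. The Grignard reagent 23, made from 3 with TMPMgCl·LiCl as in step 12, is quenched with B(OMe)3 and worked up with aqueous acid to give [3-bromo-2,6-bis(methoxymethoxy)phenyl]boronic acid F4. Rhodium-catalysed conjugate arylation of 22 ([Rh(cod)OH]2, dioxane/H2O, 50 °C), a different carbometalation that is reported to favour 1,4-addition on dienones, with protonation by water, gives 25. If the C1 epimer forms in either variant, brief DBU treatment equilibrates this enolisable centre toward the isomer with the aroyl and ring-C aryl trans-diequatorial.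

Step 16 (sixfold MOM cleavage on the finished chalcone): the 2′-hydroxychalcone can close to a flavanone, the ortho-hydroxystyrene can cyclise, and the cis aroyl/ring-A pair can ketalise. The fallback changes the order of events, sets out from 28 and returns at 32. The MOM groups are removed from 28 (same TMSOTf/2,2′-bipyridyl protocol, or ZnBr2/n-PrSH) before any chalcone exists, giving [(1R,2S,6S)-2-(3-acetyl-2,6-dihydroxyphenyl)-6-(2,4-dihydroxyphenyl)-4-methylcyclohex-3-en-1-yl]{2,4-dihydroxy-3-[(E)-3-methylbut-1-en-1-yl]phenyl}methanone F5. This is condensed unprotected with 30 (KOH, EtOH/H2O, rt, the classical polyhydroxychalcone conditions) to give 32.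

**Further compounds**
F1 | step 6 | 2,4-bis(methoxymethoxy)benzaldehyde | COCOc1ccc(C=O)c(OCOC)c1
F2 | step 6 | (E)-4-[2,4-bis(methoxymethoxy)phenyl]but-3-en-2-one | CC(=O)/C=C/c1ccc(OCOC)cc1OCOC
F3 | step 6 | 4-[2,4-bis(methoxymethoxy)phenyl]heptane-2,6-dione | CC(=O)CC(CC(C)=O)c1ccc(OCOC)cc1OCOC
F4 | step 12 | [3-bromo-2,6-bis(methoxymethoxy)phenyl]boronic acid | OB(O)c1c(OCOC)ccc(Br)c1OCOC
F5 | step 16 | [(1R,2S,6S)-2-(3-acetyl-2,6-dihydroxyphenyl)-6-(2,4-dihydroxyphenyl)-4-methylcyclohex-3-en-1-yl]{2,4-dihydroxy-3-[(E)-3-methylbut-1-en-1-yl]phenyl}methanone | CC1=C[C@H](c2c(O)ccc(C(C)=O)c2O)[C@H](C(=O)c2ccc(O)c(/C=C/C(C)C)c2O)[C@@H](c2ccc(O)cc2O)C1
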